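**Retrosynthetic overview**
1. Last bond, C2–C1′ (ring C to ring B): chromone 5 is deprotonated at C2 to the 2-chromonylzinc 7. This is an α-metalated enol ether (a masked acyl anion and β-acylvinyl anion), so the carbon that is natively the electrophilic β-position of the enone reacts as the nucleophile, and it is joined to the electrophilic C–I carbon of aryl iodide 6.
2. Chromone 5 ⇒ o-hydroxyacetophenone 3 plus one carbon from DMF-DMA; ring C closes by O1–C2 bond formation.
3. Ketone 3 ⇒ 1,2,4,5-tetramethoxybenzene 1 by Friedel–Crafts acetylation with loss of one ortho methyl in the same flask.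
4. Ring order: ring A is bought (1), ring C is built on it (step 2), ring B is bought (6) and attached last (step 3).

Assumption: the target has no stereocentre and no stereogenic axis, so it is achiral and the request for a single enantiomer needs no stereocontrol.

**Route**

Step 1
Reactants: 1 1,2,4,5-tetramethoxybenzene
Product: 3 1-(2-hydroxy-3,5,6-trimethoxyphenyl)ethan-1-one, via 2,3,5,6-tetramethoxyacetophenone 2 (not isolated)
Conditions: AcCl (1.2 equiv), AlCl3 (2.5 equiv), CH2Cl2, 0 °C → 40 °C; then ice/2 M HCl
Reagents that add atoms: acetyl chloride, CC(=O)Cl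
Why: Friedel–Crafts acylation at the only kind of free position of this electron-rich arene gives ketone 2, whose carbonyl chelates AlCl3 and directs cleavage of one of the two equivalent, crowded ortho methyl ethers (chelation-controlled O-demethylation), and the aluminium phenoxide chelate then resists a second cleavage; no stereocentre is formed.

Step 2
Reactants: 3 1-(2-hydroxy-3,5,6-trimethoxyphenyl)ethan-1-one
Product: 5 5,6,8-trimethoxy-4H-chromen-4-one, via enaminone 4 (not isolated)
Conditions: DMF-DMA (2.5 equiv), PhMe, 100 °C; evaporate; then AcOH, 100 °C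
Reagents that add atoms: N,N-dimethylformamide dimethyl acetal, COC(OC)N(C)C
Why: Condensation of the methyl ketone with DMF-DMA gives the vinylogous amide 4 (the hydrogen-bonded phenol is not methylated), and in hot AcOH the phenol adds 6-endo to the protonated enaminone and dimethylamine is eliminated (enaminone route to 3-unsubstituted chromones), which closes ring C; no stereocentre is formed.

Step 3
Reactants: 5 5,6,8-trimethoxy-4H-chromen-4-one; 6 2-iodo-1,4-dimethoxybenzene
Product: 8 2-(2,5-dimethoxyphenyl)-5,6,8-trimethoxy-4H-chromen-4-one, via 2-chromonylzinc chloride 7 (not isolated)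
Conditions: TMPZnCl·LiCl (TMP = 2,2,6,6-tetramethylpiperidin-1-yl; 1.2 equiv), THF, 25 °C, 1 h; then 6 (1.1 equiv), Pd(dba)2 (3 mol %), P(2-furyl)3 (6 mol %), 50 °C
Reagents that add atoms: none
Why: The vinylic C2–H next to the ring oxygen is the most acidic C–H of 5, so the magnesium-free TMP zinc amide (directed C–H zincation) gives the 2-chromonylzinc 7, an α-metalated enol ether in which the natively electrophilic C2 has become the nucleophile, and this polarity-reversed carbon is joined to the electrophilic C–I carbon of 6 by Negishi cross-coupling through zerovalent palladium; the ketone, the five methyl ethers and the aryl iodide tolerate the mild zinc amide, and no stereocentre is formed.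

**Compound list**
1 | 1,2,4,5-tetramethoxybenzene | COc1cc(OC)c(OC)cc1OC | starting material
2 | 1-(2,3,5,6-tetramethoxyphenyl)ethan-1-one (2,3,5,6-tetramethoxyacetophenone) | CC(=O)c1c(OC)c(OC)cc(OC)c1OC | intermediate
3 | 1-(2-hydroxy-3,5,6-trimethoxyphenyl)ethan-1-one | CC(=O)c1c(O)c(OC)cc(OC)c1OC | intermediate
4 | (E)-3-(dimethylamino)-1-(2-hydroxy-3,5,6-trimethoxyphenyl)prop-2-en-1-one | CN(C)/C=C/C(=O)c1c(O)c(OC)cc(OC)c1OC | intermediate
5 | 5,6,8-trimethoxy-4H-chromen-4-one | COc1cc(OC)c2occc(=O)c2c1OC | intermediate
6 | 2-iodo-1,4-dimethoxybenzene | COc1ccc(OC)c(I)c1 | starting material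
7 | chloro(5,6,8-trimethoxy-4-oxo-4H-chromen-2-yl)zinc, as its LiCl complex | COc1cc(OC)c2oc([Zn]Cl)cc(=O)c2c1OC | intermediate
8 | 2-(2,5-dimethoxyphenyl)-5,6,8-trimethoxy-4H-chromen-4-one (CNP0277731.0; achiral) | COc1ccc(OC)c(-c2cc(=O)c3c(OC)c(OC)cc(OC)c3o2)c1 | target

**Step count and risks**

Total step count: 3. Longest linear sequence: 3 (1 → 3 → 5 → 8).

Most likely to fail, first: step 3. A lithium or zinc chelate between the C4 carbonyl and the 5-methoxy group could steer the base to C3 and give the 3-aryl regioisomer after coupling. The ortho-methoxy, electron-rich iodide 6 may also couple slowly. The fallback gives up the metalated chromone and builds the C2–aryl unit with normal polarity. It sets out from 3 and comes back to the route at 8. Claisen–Schmidt condensation of 3 with 2,5-dimethoxybenzaldehyde (KOH, EtOH, 25 °C) gives (E)-3-(2,5-dimethoxyphenyl)-1-(2-hydroxy-3,5,6-trimethoxyphenyl)prop-2-en-1-one F1. Oxidative cyclisation of this chalcone with I2 (10 mol %) in DMSO at 130 °C then gives 8.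

Second: step 1. Acylation between two methoxy groups may be slow, and excess AlCl3 can over-demethylate or degrade the very electron-rich arene. The fallback replaces electrophilic substitution by directed lithiation and separates the demethylation. It sets out from 1 and comes back at 3. Lithiation of 1 (n-BuLi, TMEDA, THF, 0 °C) gives (2,3,5,6-tetramethoxyphenyl)lithium F2. This is acetylated with N-methoxy-N-methylacetamide (−78 °C → 25 °C, aq. HCl quench) to give ketone 2, now isolated. BCl3 (1.1 equiv, CH2Cl2, −78 → 0 °C, aqueous work-up) then removes one of the two equivalent ortho methyl groups to give 3.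

Third: step 2. The acetyl group flanked by OH and OMe may condense slowly with DMF-DMA, and some phenol O-methylation by the acetal is possible. The fallback brings in the C2 carbon by Claisen formylation. It sets out from 3 and comes back at 5. Treating 3 with NaH (3 equiv) and ethyl formate in THF (0 → 25 °C, aq. HCl quench) gives 2-hydroxy-5,6,8-trimethoxychroman-4-one F3 as the racemic hemiacetal. Dehydration with catalytic H2SO4 in AcOH at 60 °C gives 5.

**Further compounds**
F1 | step 3 | (E)-3-(2,5-dimethoxyphenyl)-1-(2-hydroxy-3,5,6-trimethoxyphenyl)prop-2-en-1-one | COc1ccc(OC)c(/C=C/C(=O)c2c(O)c(OC)cc(OC)c2OC)c1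
F2 | step 1 | (2,3,5,6-tetramethoxyphenyl)lithium | [Li]c1c(OC)c(OC)cc(OC)c1OC
F3 | step 2 | 2-hydroxy-5,6,8-trimethoxychroman-4-one (racemic hemiacetal) | COc1cc(OC)c2OC(O)CC(=O)c2c1OC
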